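**Retrosynthetic overview**
- The hydroquinone comes from its quinone (dithionite), and the quinone from the hydroquinone dimethyl ether by oxidative demethylation. No ring is built: the only ring, the arene, is carried in from 4-methoxy-2-methylphenol.
- C5–C6 bond: Nozaki–Hiyama–Kishi coupling of an aryl aldehyde (fragment A, C1–C5) with a vinyl iodide enone (fragment B, C6–C16), then oxidation to the 5-ketone.
- Fragment A: C1–C2 bond by Pd-catalysed coupling of a benzylic bromide with an E-alkenylalane from Zr-catalysed carboalumination (sets 2E).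
- Fragment B: carboalumination/iodination of pent-4-yn-1-ol (sets 6E), Wittig reaction to an (E)-2-methyl enal, ene-reductase/alcohol dehydrogenase cascade (sets C11 as S), alkenylzinc addition (sets 13E) and oxidation.

Assumption: an (S)-selective ene-reductase of the Old Yellow Enzyme family is used (the usual sense for (E)-2-methyl-2-enals); the two carbinol centres made on the way are left as epimer mixtures because both become ketones. Chain atoms are numbered C1 (benzylic CH2) to C16.

**Fragment A**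

Step 1
Reactants: 1 4-methoxy-2-methylphenol
Product: 2 2-hydroxy-5-methoxy-3-methylbenzaldehyde
Conditions: MgCl2, Et3N, (CH2O)n, MeCN, reflux
Reagents that add atoms: formaldehyde (from paraformaldehyde) C=O
Why: The magnesium phenoxide-directed ortho-formylation (Casnati–Skattebøl) can only go to the single free ortho position, which fixes the substitution pattern of the target arene.

Step 2
Reactants: 2 2-hydroxy-5-methoxy-3-methylbenzaldehyde
Product: 3 2,5-dimethoxy-3-methylbenzaldehyde
Conditions: MeI, K2CO3, DMF, rt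
Reagents that add atoms: iodomethane CI
Why: Williamson O-methylation gives a hydroquinone dimethyl ether that is inert to every later organometallic step.

Step 3
Reactants: 3 2,5-dimethoxy-3-methylbenzaldehyde
Product: 4 (2,5-dimethoxy-3-methylphenyl)methanol
Conditions: NaBH4, MeOH, 0 °C
Reagents that add atoms: none
Why: Borohydride reduction of the aryl aldehyde gives the benzylic alcohol cleanly.

Step 4
Reactants: 4 (2,5-dimethoxy-3-methylphenyl)methanol
Product: 5 1-(bromomethyl)-2,5-dimethoxy-3-methylbenzene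
Conditions: PBr3, Et2O, 0 °C
Reagents that add atoms: phosphorus tribromide BrP(Br)Br
Why: Nucleophilic substitution through the phosphite ester converts the electron-rich benzylic alcohol into the cross-coupling electrophile.

Step 5
Reactants: 5 1-(bromomethyl)-2,5-dimethoxy-3-methylbenzene; 6 tert-butyl(but-3-yn-1-yloxy)dimethylsilane
Product: 8 tert-butyl{[(3E)-5-(2,5-dimethoxy-3-methylphenyl)-3-methylpent-3-en-1-yl]oxy}dimethylsilane, via alkenyldimethylalane 7 (not isolated)
Conditions: 6, AlMe3 (2 equiv), Cp2ZrCl2 (25 mol %), CH2Cl2, 0 °C to rt; volatiles removed; then 5, Pd(PPh3)4 (5 mol %), THF, rt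
Reagents that add atoms: trimethylaluminium C[Al](C)C
Why: Negishi carboalumination adds Me and Al syn across the alkyne (Me to the internal carbon) and the Pd-catalysed Negishi cross-coupling with the benzylic bromide goes with retention, so the 2E trisubstituted alkene forms as one isomer.

Step 6
Reactants: 8 tert-butyl{[(3E)-5-(2,5-dimethoxy-3-methylphenyl)-3-methylpent-3-en-1-yl]oxy}dimethylsilane
Product: 9 (3E)-5-(2,5-dimethoxy-3-methylphenyl)-3-methylpent-3-en-1-ol
Conditions: HF·pyridine, pyridine, THF, 0 °C to rt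
Reagents that add atoms: none
Why: Fluoride-driven desilylation frees the primary alcohol without touching the aryl methyl ethers or the alkene.

Step 7
Reactants: 9 (3E)-5-(2,5-dimethoxy-3-methylphenyl)-3-methylpent-3-en-1-ol
Product: 10 (3E)-5-(2,5-dimethoxy-3-methylphenyl)-3-methylpent-3-enal
Conditions: Dess–Martin periodinane, NaHCO3, CH2Cl2, 0 °C to rt; used at once
Reagents that add atoms: none
Why: Buffered Dess–Martin oxidation gives the β,γ-unsaturated aldehyde without acid or base that would move the alkene into conjugation.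

**Fragment B**

Step 8
Reactants: 11 pent-4-yn-1-ol
Product: 13 (4E)-5-iodo-4-methylpent-4-en-1-ol, via alkenylalane alkoxide 12 (not isolated)
Conditions: AlMe3 (3 equiv), Cp2ZrCl2 (25 mol %), CH2Cl2, 0 °C to rt; then I2, THF, −30 to 0 °C; 1 M HCl work-up
Reagents that add atoms: trimethylaluminium C[Al](C)C; iodine [I][I]
Why: Negishi carboalumination (syn, Me to the internal carbon) followed by iodinolysis of the carbon–aluminium bond with retention gives the E-configured 1-iodo-2-methylalkene that becomes the 6E alkene.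

Step 9
Reactants: 13 (4E)-5-iodo-4-methylpent-4-en-1-ol
Product: 14 (4E)-5-iodo-4-methylpent-4-enal
Conditions: Dess–Martin periodinane, NaHCO3, CH2Cl2, 0 °C to rt
Reagents that add atoms: none
Why: Dess–Martin oxidation of a primary alcohol stops at the aldehyde and leaves the vinyl iodide alone.

Step 10
Reactants: 14 (4E)-5-iodo-4-methylpent-4-enal; 15 2-(triphenyl-λ5-phosphanylidene)propanal
Product: 16 (2E,6E)-7-iodo-2,6-dimethylhepta-2,6-dienal
Conditions: toluene, 90 °C; minor Z isomer removed by chromatography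
Reagents that add atoms: none
Why: The Wittig reaction of a stabilised formyl ylide is E-selective and gives the geometrically pure (E)-2-methyl-2-enal that the enzyme needs.

Step 11
Reactants: 16 (2E,6E)-7-iodo-2,6-dimethylhepta-2,6-dienal
Product: 18 (2S,6E)-7-iodo-2,6-dimethylhept-6-en-1-ol, via (2S)-aldehyde 17 (not isolated)
Conditions: ene-reductase (Old Yellow Enzyme family, OYE3), NADP+ (cat.), glucose dehydrogenase, D-glucose, KH2PO4/K2HPO4 buffer pH 7.0 with MTBE co-phase, 30 °C; after the enal is consumed alcohol dehydrogenase (horse liver), NAD+ (cat.), same pot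
Reagents that add atoms: none
Why: In this biocatalytic asymmetric C=C reduction the flavin-dependent ene-reductase delivers hydride to C3 and a proton to C2 from opposite faces of the carbonyl-activated alkene only, setting C2 as S and sparing the vinyl iodide, and the alcohol dehydrogenase then fixes the labile α-centre as the stable alcohol.

Step 12
Reactants: 18 (2S,6E)-7-iodo-2,6-dimethylhept-6-en-1-ol
Product: 17 (2S,6E)-7-iodo-2,6-dimethylhept-6-enal
Conditions: Dess–Martin periodinane, NaHCO3, CH2Cl2, 0 °C; used crude at once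
Reagents that add atoms: none
Why: Buffered Dess–Martin oxidation returns the α-methyl aldehyde without epimerisation.

Step 13
Reactants: 17 (2S,6E)-7-iodo-2,6-dimethylhept-6-enal; 19 trimethyl[(2-methylbut-3-yn-2-yl)oxy]silane
Product: 23 (3E,6S,10E)-11-iodo-2,6,10-trimethylundeca-3,10-diene-2,5-diol (C5 epimer mixture), via alkenylzirconocene chloride 20 (not isolated), via alkenylmethylzinc 21 (not isolated), via trimethylsilyl ether 22 (not isolated)
Conditions: 19, Cp2Zr(H)Cl, CH2Cl2, rt; Me2Zn, −65 °C; 17, 0 °C; aq NH4Cl; crude with K2CO3 (cat.), MeOH, rt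
Reagents that add atoms: none
Why: Schwartz hydrozirconation (syn, Zr to the terminal carbon) fixes 13E, zirconium-to-zinc transmetalation gives a non-basic alkenylzinc that adds 1,2 to the aldehyde without epimerising the α-centre or touching the vinyl iodide, and methanolysis removes the silyl group.

Step 14
Reactants: 23 (3E,6S,10E)-11-iodo-2,6,10-trimethylundeca-3,10-diene-2,5-diol
Product: 24 (3E,6S,10E)-2-hydroxy-11-iodo-2,6,10-trimethylundeca-3,10-dien-5-one
Conditions: Dess–Martin periodinane, NaHCO3, CH2Cl2, 0 °C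
Reagents that add atoms: none
Why: Dess–Martin oxidation converts only the secondary allylic carbinol (the tertiary one cannot be oxidised) into the γ-hydroxy enone and leaves C6 untouched.

**Union and end game**

Step 15
Reactants: 10 (3E)-5-(2,5-dimethoxy-3-methylphenyl)-3-methylpent-3-enal; 24 (3E,6S,10E)-2-hydroxy-11-iodo-2,6,10-trimethylundeca-3,10-dien-5-one
Product: 26 (2E,6E,11S,13E)-1-(2,5-dimethoxy-3-methylphenyl)-5,15-dihydroxy-3,7,11,15-tetramethylhexadeca-2,6,13-trien-12-one (C5 epimer mixture), via alkenylchromium dichloride 25 (not isolated)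
Conditions: CrCl2 (6 equiv), NiCl2 (2 mol %), DMSO, rt
Reagents that add atoms: none
Why: In the Nozaki–Hiyama–Kishi reaction the nickel-catalysed alkenylchromium species keeps its E geometry and adds to the aldehyde in preference to the enone, under non-basic conditions that tolerate the free tertiary alcohol.

Step 16
Reactants: 26 (2E,6E,11S,13E)-1-(2,5-dimethoxy-3-methylphenyl)-5,15-dihydroxy-3,7,11,15-tetramethylhexadeca-2,6,13-trien-12-one
Product: 27 (2E,6E,11S,13E)-1-(2,5-dimethoxy-3-methylphenyl)-15-hydroxy-3,7,11,15-tetramethylhexadeca-2,6,13-triene-5,12-dione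
Conditions: Dess–Martin periodinane, NaHCO3, CH2Cl2, 0 °C
Reagents that add atoms: none
Why: Buffered Dess–Martin oxidation gives the skipped dienone without isomerising the 2E alkene into conjugation.

Step 17
Reactants: 27 (2E,6E,11S,13E)-1-(2,5-dimethoxy-3-methylphenyl)-15-hydroxy-3,7,11,15-tetramethylhexadeca-2,6,13-triene-5,12-dione
Product: 28 2-[(2E,6E,11S,13E)-15-hydroxy-3,7,11,15-tetramethyl-5,12-dioxohexadeca-2,6,13-trien-1-yl]-6-methylcyclohexa-2,5-diene-1,4-dione
Conditions: (NH4)2Ce(NO3)6 (2.5 equiv), MeCN/H2O 2:1, 0 °C, 15 min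
Reagents that add atoms: water O
Why: Oxidative demethylation by tetravalent cerium (electron transfer from the electron-rich arene, attack of water, loss of methanol) gives the p-quinone under brief, weakly acidic conditions that spare the enones and C11.

Step 18
Reactants: 28 2-[(2E,6E,11S,13E)-15-hydroxy-3,7,11,15-tetramethyl-5,12-dioxohexadeca-2,6,13-trien-1-yl]-6-methylcyclohexa-2,5-diene-1,4-dione
Product: 29 (2E,6E,11S,13E)-1-(2,5-dihydroxy-3-methylphenyl)-15-hydroxy-3,7,11,15-tetramethylhexadeca-2,6,13-triene-5,12-dione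
Conditions: Na2S2O4, EtOAc/H2O, rt, argon, degassed solvents
Reagents that add atoms: none
Why: Two-electron reduction of the quinone by dithionite gives the hydroquinone at neutral pH, where neither enone is reduced and nothing can isomerise or epimerise.

**Compound list**
1 | 4-methoxy-2-methylphenol | COc1ccc(O)c(C)c1 | starting material
2 | 2-hydroxy-5-methoxy-3-methylbenzaldehyde | COc1cc(C)c(O)c(C=O)c1 | intermediate
3 | 2,5-dimethoxy-3-methylbenzaldehyde | COc1cc(C)c(OC)c(C=O)c1 | intermediate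
4 | (2,5-dimethoxy-3-methylphenyl)methanol | COc1cc(C)c(OC)c(CO)c1 | intermediate
5 | 1-(bromomethyl)-2,5-dimethoxy-3-methylbenzene | COc1cc(C)c(OC)c(CBr)c1 | intermediate
6 | tert-butyl(but-3-yn-1-yloxy)dimethylsilane | C#CCCO[Si](C)(C)C(C)(C)C | starting material
7 | [(1E)-4-(tert-butyldimethylsilyloxy)-2-methylbut-1-en-1-yl]dimethylalane | C[Al](C)/C=C(\C)CCO[Si](C)(C)C(C)(C)C | intermediate
8 | tert-butyl{[(3E)-5-(2,5-dimethoxy-3-methylphenyl)-3-methylpent-3-en-1-yl]oxy}dimethylsilane | COc1cc(C)c(OC)c(C/C=C(\C)CCO[Si](C)(C)C(C)(C)C)c1 | intermediate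
9 | (3E)-5-(2,5-dimethoxy-3-methylphenyl)-3-methylpent-3-en-1-ol | COc1cc(C)c(OC)c(C/C=C(\C)CCO)c1 | intermediate
10 | (3E)-5-(2,5-dimethoxy-3-methylphenyl)-3-methylpent-3-enal | COc1cc(C)c(OC)c(C/C=C(\C)CC=O)c1 | intermediate
11 | pent-4-yn-1-ol | C#CCCCO | starting material
12 | [(1E)-5-(dimethylalumanyloxy)-2-methylpent-1-en-1-yl]dimethylalane | C[Al](C)/C=C(\C)CCCO[Al](C)C | intermediate
13 | (4E)-5-iodo-4-methylpent-4-en-1-ol | OCCC/C(C)=C/I | intermediate
14 | (4E)-5-iodo-4-methylpent-4-enal | O=CCC/C(C)=C/I | intermediate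
15 | 2-(triphenyl-λ5-phosphanylidene)propanal | CC(C=O)=P(c1ccccc1)(c1ccccc1)c1ccccc1 | starting material
16 | (2E,6E)-7-iodo-2,6-dimethylhepta-2,6-dienal | O=C/C(C)=C/CC/C(C)=C/I | intermediate
17 | (2S,6E)-7-iodo-2,6-dimethylhept-6-enal | O=C[C@@H](C)CCC/C(C)=C/I | intermediate
18 | (2S,6E)-7-iodo-2,6-dimethylhept-6-en-1-ol | OC[C@@H](C)CCC/C(C)=C/I | intermediate
19 | trimethyl[(2-methylbut-3-yn-2-yl)oxy]silane | C#CC(C)(C)O[Si](C)(C)C | starting material
20 | chlorobis(cyclopentadienyl)[(1E)-3-methyl-3-(trimethylsilyloxy)but-1-en-1-yl]zirconium | C[Si](C)(C)OC(C)(C)/C=C/[Zr](Cl)(C1C=CC=C1)C1C=CC=C1 | intermediate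
21 | methyl[(1E)-3-methyl-3-(trimethylsilyloxy)but-1-en-1-yl]zinc | C[Zn]/C=C/C(C)(C)O[Si](C)(C)C | intermediate
22 | (3E,6S,10E)-11-iodo-2,6,10-trimethyl-2-(trimethylsilyloxy)undeca-3,10-dien-5-ol (C5 epimer mixture) | C[Si](C)(C)OC(C)(C)/C=C/C(O)[C@@H](C)CCC/C(C)=C/I | intermediate
23 | (3E,6S,10E)-11-iodo-2,6,10-trimethylundeca-3,10-diene-2,5-diol (C5 epimer mixture) | CC(C)(O)/C=C/C(O)[C@@H](C)CCC/C(C)=C/I | intermediate
24 | (3E,6S,10E)-2-hydroxy-11-iodo-2,6,10-trimethylundeca-3,10-dien-5-one | CC(C)(O)/C=C/C(=O)[C@@H](C)CCC/C(C)=C/I | intermediate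
25 | dichloro[(1E,6S,8E)-10-hydroxy-2,6,10-trimethyl-7-oxoundeca-1,8-dien-1-yl]chromium | Cl[Cr](Cl)/C=C(\C)CCC[C@H](C)C(=O)/C=C/C(C)(C)O | intermediate
26 | (2E,6E,11S,13E)-1-(2,5-dimethoxy-3-methylphenyl)-5,15-dihydroxy-3,7,11,15-tetramethylhexadeca-2,6,13-trien-12-one (C5 epimer mixture) | COc1cc(C)c(OC)c(C/C=C(\C)CC(O)/C=C(\C)CCC[C@H](C)C(=O)/C=C/C(C)(C)O)c1 | intermediate
27 | (2E,6E,11S,13E)-1-(2,5-dimethoxy-3-methylphenyl)-15-hydroxy-3,7,11,15-tetramethylhexadeca-2,6,13-triene-5,12-dione | COc1cc(C)c(OC)c(C/C=C(\C)CC(=O)/C=C(\C)CCC[C@H](C)C(=O)/C=C/C(C)(C)O)c1 | intermediate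
28 | 2-[(2E,6E,11S,13E)-15-hydroxy-3,7,11,15-tetramethyl-5,12-dioxohexadeca-2,6,13-trien-1-yl]-6-methylcyclohexa-2,5-diene-1,4-dione | CC1=CC(=O)C=C(C/C=C(\C)CC(=O)/C=C(\C)CCC[C@H](C)C(=O)/C=C/C(C)(C)O)C1=O | intermediate
29 | (2E,6E,11S,13E)-1-(2,5-dihydroxy-3-methylphenyl)-15-hydroxy-3,7,11,15-tetramethylhexadeca-2,6,13-triene-5,12-dione (CNP0221594.1) | C/C(=C\C(=O)C/C(C)=C/Cc1cc(O)cc(C)c1O)CCC[C@H](C)C(=O)/C=C/C(C)(C)O | target

**Step count**
Total: 18 steps (7 to fragment A, 7 to fragment B, 4 after the union).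
Longest linear sequence: 11 steps (steps 8–18; the branch through steps 1–7 is equally long).

**Three steps most likely to fail**

Step 11 (ene-reductase/alcohol dehydrogenase cascade). The lipophilic iodo-dienal may be a slow substrate, the alcohol dehydrogenase can reduce unreacted enal to a dead-end allylic alcohol, and the intermediate aldehyde can racemise in buffer. The fallback sets out from 13 and comes back at 18. Alcohol 13 is converted with I2, PPh3 and imidazole into (1E)-1,5-diiodo-2-methylpent-1-ene F1. Its primary iodide is coupled with vinylmagnesium bromide under CuI catalysis (THF, −30 °C) to give (1E)-1-iodo-2-methylhepta-1,6-diene F2. Zirconium-catalysed asymmetric carboalumination of the terminal alkene of F2 (AlMe3, (+)-(NMI)2ZrCl2 cat., CH2Cl2, then O2) gives 18 directly. The stereocentre is then set by asymmetric carbon–carbon bond formation instead of C=C reduction, steps 9 to 11 drop out, and the expected cost is a lower enantiomeric excess.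

Step 15 (CrCl2/NiCl2 coupling). A trisubstituted vinyl iodide inserts slowly, aldehyde 10 can slip into conjugation, and the enone of 24 is exposed to divalent chromium. The fallback sets out from 23 and comes back at 27. Diol 23, which has no ketone yet, is coupled with 10 under CrCl2/NiCl2 in DMSO to give (2E,6E,11S,13E)-1-(2,5-dimethoxy-3-methylphenyl)-3,7,11,15-tetramethylhexadeca-2,6,13-triene-5,12,15-triol F3. Both secondary carbinols of F3 are then oxidised together with Dess–Martin periodinane to reach 27, so the enone and its acidic α-centre appear only after the organochromium step; steps 14 and 16 merge into this one oxidation.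

Step 17 ((NH4)2Ce(NO3)6 on the complete skeleton). Over-oxidation at allylic positions or poor mass balance is possible on a substrate carrying two enones. The fallback sets out from 9 and comes back at 29, moving the oxidant to an early, robust intermediate:
- Alcohol 9 is oxidised with (NH4)2Ce(NO3)6 to 2-[(2E)-5-hydroxy-3-methylpent-2-en-1-yl]-6-methylcyclohexa-2,5-diene-1,4-dione F4.
- F4 is reduced with Na2S2O4 to 2-[(2E)-5-hydroxy-3-methylpent-2-en-1-yl]-6-methylbenzene-1,4-diol F5.
- F5 is persilylated (TBSCl, imidazole, DMF) to tert-butyl{[(3E)-5-{2,5-bis[(tert-butyldimethylsilyl)oxy]-3-methylphenyl}-3-methylpent-3-en-1-yl]oxy}dimethylsilane F6.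
- Camphorsulfonic acid in MeOH at 0 °C frees only the primary alcohol, giving (3E)-5-[2,5-bis(tert-butyldimethylsilyloxy)-3-methylphenyl]-3-methylpent-3-en-1-ol F7.
- Dess–Martin oxidation gives (3E)-5-[2,5-bis(tert-butyldimethylsilyloxy)-3-methylphenyl]-3-methylpent-3-enal F8.
- CrCl2/NiCl2 coupling of F8 with 24 gives (2E,6E,11S,13E)-1-[2,5-bis(tert-butyldimethylsilyloxy)-3-methylphenyl]-5,15-dihydroxy-3,7,11,15-tetramethylhexadeca-2,6,13-trien-12-one F9.
- Dess–Martin oxidation gives (2E,6E,11S,13E)-1-[2,5-bis(tert-butyldimethylsilyloxy)-3-methylphenyl]-15-hydroxy-3,7,11,15-tetramethylhexadeca-2,6,13-triene-5,12-dione F10.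
- Bu4NF buffered with AcOH (THF, 0 °C) then gives 29, with no oxidant ever meeting the finished skeleton.

**Further compounds**
F1 | step 11 | (1E)-1,5-diiodo-2-methylpent-1-ene | ICCC/C(C)=C/I
F2 | step 11 | (1E)-1-iodo-2-methylhepta-1,6-diene | C=CCCC/C(C)=C/I
F3 | step 15 | (2E,6E,11S,13E)-1-(2,5-dimethoxy-3-methylphenyl)-3,7,11,15-tetramethylhexadeca-2,6,13-triene-5,12,15-triol | COc1cc(C)c(OC)c(C/C=C(\C)CC(O)/C=C(\C)CCC[C@H](C)C(O)/C=C/C(C)(C)O)c1
F4 | step 17 | 2-[(2E)-5-hydroxy-3-methylpent-2-en-1-yl]-6-methylcyclohexa-2,5-diene-1,4-dione | CC1=CC(=O)C=C(C/C=C(\C)CCO)C1=O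
F5 | step 17 | 2-[(2E)-5-hydroxy-3-methylpent-2-en-1-yl]-6-methylbenzene-1,4-diol | Cc1cc(O)cc(C/C=C(\C)CCO)c1O
F6 | step 17 | tert-butyl{[(3E)-5-{2,5-bis[(tert-butyldimethylsilyl)oxy]-3-methylphenyl}-3-methylpent-3-en-1-yl]oxy}dimethylsilane | CC(C)(C)[Si](C)(C)OCC/C(C)=C/Cc1cc(O[Si](C)(C)C(C)(C)C)cc(C)c1O[Si](C)(C)C(C)(C)C
F7 | step 17 | (3E)-5-[2,5-bis(tert-butyldimethylsilyloxy)-3-methylphenyl]-3-methylpent-3-en-1-ol | OCC/C(C)=C/Cc1cc(O[Si](C)(C)C(C)(C)C)cc(C)c1O[Si](C)(C)C(C)(C)C
F8 | step 17 | (3E)-5-[2,5-bis(tert-butyldimethylsilyloxy)-3-methylphenyl]-3-methylpent-3-enal | O=CC/C(C)=C/Cc1cc(O[Si](C)(C)C(C)(C)C)cc(C)c1O[Si](C)(C)C(C)(C)C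
F9 | step 17 | (2E,6E,11S,13E)-1-[2,5-bis(tert-butyldimethylsilyloxy)-3-methylphenyl]-5,15-dihydroxy-3,7,11,15-tetramethylhexadeca-2,6,13-trien-12-one | CC(C)(C)[Si](C)(C)Oc1cc(C)c(O[Si](C)(C)C(C)(C)C)c(C/C=C(\C)CC(O)/C=C(\C)CCC[C@H](C)C(=O)/C=C/C(C)(C)O)c1
F10 | step 17 | (2E,6E,11S,13E)-1-[2,5-bis(tert-butyldimethylsilyloxy)-3-methylphenyl]-15-hydroxy-3,7,11,15-tetramethylhexadeca-2,6,13-triene-5,12-dione | CC(C)(C)[Si](C)(C)Oc1cc(C)c(O[Si](C)(C)C(C)(C)C)c(C/C=C(\C)CC(=O)/C=C(\C)CCC[C@H](C)C(=O)/C=C/C(C)(C)O)c1
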